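**Retrosynthetic overview**
1. Target 41 ⇐ ring-closing metathesis at C4=C5 of diene 40 (macrocycle closed last) ⇐ angeloylation of alcohol 37.
2. 37 ⇐ key C7–C8 bond: intermolecular zinc Barbier allylation of furanone aldehyde 24 (fragment A) with bromobutenolide 35 (fragment B); this also creates the α-methylene-γ-lactone and sets C7 and C8.
3. 24 ⇐ 3(2H)-furanone by gold-catalysed cyclisation of γ-hydroxy ynone 19 ⇐ Weinreb amide 11 (from (S)-lactic acid; Seebach alkylation sets C10) + enyne 16 (fragment C).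
4. 35 ⇐ (S)-5-oxotetrahydrofuran-2-carboxylic acid 25 (sets C6) by Wittig methylenation, selenoxide elimination and Appel bromination.
5. Ring order: furanone (fragment A) and butenolide (fragment B) → α-methylene lactone at the Barbier step → macrocycle by metathesis.

Assumption: positions are given in germacrane numbering (C6 lactone carbinol, C8 ester carbinol, C10 quaternary carbon, C15 acetoxymethyl), and acid 25 (made industrially from L-glutamic acid) is taken as a cheap commercial starting material.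

**Fragment A**

Step 1
Reactants: 1 (S)-lactic acid; 2 pivalaldehyde
Product: 3 (2S,5S)-2-tert-butyl-5-methyl-1,3-dioxolan-4-one
Conditions: TsOH·H2O (cat.), H2SO4 (cat.), pentane, reflux, Dean–Stark; recrystallise at −78 °C
Reagents that add atoms: none
Why: Acid-catalysed acetalisation with water removal gives mainly the cis dioxolanone, purified by crystallisation, so the acetal centre (2S) stores the lactate chirality (Seebach self-regeneration of stereocentres).

Step 2
Reactants: 3 (2S,5S)-2-tert-butyl-5-methyl-1,3-dioxolan-4-one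
Product: 5 (2S,5R)-2-tert-butyl-5-methyl-5-(prop-2-en-1-yl)-1,3-dioxolan-4-one, via lithium enolate 4 (not isolated)
Conditions: LiN(i-Pr)2, THF, −78 °C; allyl bromide, −78 → −30 °C
Reagents that add atoms: allyl bromide, C=CCBr
Why: Enolate alkylation occurs anti to the tert-butyl group, so allyl replaces H with retention and sets the future C10 quaternary centre as R.

Step 3
Reactants: 5 (2S,5R)-2-tert-butyl-5-methyl-5-(prop-2-en-1-yl)-1,3-dioxolan-4-one
Product: 8 (3R)-3-hydroxy-3-methyloxolan-2-one, via aldehyde 6 (not isolated), via alcohol 7 (not isolated)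
Conditions: O3, CH2Cl2/MeOH, −78 °C; Me2S; NaBH4, EtOH, −20 °C; then TsOH·H2O (cat.), CH2Cl2, rt
Reagents that add atoms: ozone, [O-][O+]=O
Why: Ozonolysis and aldehyde-selective borohydride reduction give a primary alcohol that lactonises onto the activated dioxolanone carbonyl (transacylation) and expels pivalaldehyde, leaving the quaternary centre untouched.

Step 4
Reactants: 8 (3R)-3-hydroxy-3-methyloxolan-2-one
Product: 9 (2R)-2,4-dihydroxy-N-methoxy-N,2-dimethylbutanamide
Conditions: MeNHOMe·HCl, AlMe3, CH2Cl2, 0 °C → rt; aq. potassium sodium tartrate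
Reagents that add atoms: N,O-dimethylhydroxylamine hydrochloride, CNOC.Cl
Why: Weinreb aminolysis of the lactone by the aluminium amide opens the ring to the hydroxy Weinreb amide, which is silylated at once to prevent relactonisation.

Step 5
Reactants: 9 (2R)-2,4-dihydroxy-N-methoxy-N,2-dimethylbutanamide
Product: 11 (2R)-4-[(tert-butyldiphenylsilyl)oxy]-N-methoxy-N,2-dimethyl-2-[(trimethylsilyl)oxy]butanamide, via mono-silyl ether 10 (not isolated)
Conditions: TBDPSCl (1.05 equiv), imidazole, DMF, 0 °C; then TMSCl, rt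
Reagents that add atoms: tert-butyl(chloro)diphenylsilane, CC(C)(C)[Si](Cl)(c1ccccc1)c1ccccc1; chlorotrimethylsilane, C[Si](C)(C)Cl
Why: Sequential silylation: the bulky TBDPS chloride takes only the primary hydroxyl, and the small TMS chloride then caps the tertiary hydroxyl as a labile ether.

**Fragment C**

Step 6
Reactants: 12 2-bromoprop-2-en-1-ol
Product: 13 [(2-bromoprop-2-en-1-yl)oxy](tert-butyl)dimethylsilane
Conditions: TBSCl, imidazole, CH2Cl2, 0 °C → rt
Reagents that add atoms: tert-butyl(chloro)dimethylsilane, CC(C)(C)[Si](C)(C)Cl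
Why: Standard silyl protection of the primary allylic alcohol that will become the C15 oxygen.

Step 7
Reactants: 13 [(2-bromoprop-2-en-1-yl)oxy](tert-butyl)dimethylsilane; 14 ethynyltrimethylsilane
Product: 15 tert-butyldimethyl{[2-methylidene-4-(trimethylsilyl)but-3-yn-1-yl]oxy}silane
Conditions: Pd(PPh3)2Cl2 (3 mol %), CuI (5 mol %), Et3N, THF, rt → 40 °C
Reagents that add atoms: none
Why: Sonogashira coupling (zerovalent palladium inserts into the vinyl bromide, copper acetylide transmetalates) builds the C2–C3–C4 enyne.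

Step 8
Reactants: 15 tert-butyldimethyl{[2-methylidene-4-(trimethylsilyl)but-3-yn-1-yl]oxy}silane
Product: 16 tert-butyldimethyl[(2-methylidenebut-3-yn-1-yl)oxy]silane
Conditions: K2CO3 (0.2 equiv), MeOH, 0 °C
Reagents that add atoms: none
Why: Methanolytic protiodesilylation cleaves only the alkynyl C–Si bond and leaves the TBS ether intact.

**Fragment A, continued**

Step 9
Reactants: 11 (2R)-4-[(tert-butyldiphenylsilyl)oxy]-N-methoxy-N,2-dimethyl-2-[(trimethylsilyl)oxy]butanamide; 16 tert-butyldimethyl[(2-methylidenebut-3-yn-1-yl)oxy]silane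
Product: 19 (3R)-7-{[(tert-butyldimethylsilyl)oxy]methyl}-1-[(tert-butyldiphenylsilyl)oxy]-3-hydroxy-3-methyloct-7-en-5-yn-4-one, via lithium acetylide 17 (not isolated), via silyl ynone 18 (not isolated)
Conditions: 16, n-BuLi, THF, −78 °C; add 11, −78 → 0 °C; sat. aq. NH4Cl; then citric acid, MeOH, 0 °C
Reagents that add atoms: none
Why: Weinreb ketone synthesis (the chelated tetrahedral intermediate stops over-addition) gives the ynone, and mild acid methanolysis removes only the tertiary TMS ether.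

Step 10
Reactants: 19 (3R)-7-{[(tert-butyldimethylsilyl)oxy]methyl}-1-[(tert-butyldiphenylsilyl)oxy]-3-hydroxy-3-methyloct-7-en-5-yn-4-one
Product: 20 (2R)-5-{3-[(tert-butyldimethylsilyl)oxy]prop-1-en-2-yl}-2-{2-[(tert-butyldiphenylsilyl)oxy]ethyl}-2-methylfuran-3(2H)-one
Conditions: (p-CF3C6H4)3PAuCl (5 mol %), AgOTf (5 mol %), toluene, rt
Reagents that add atoms: none
Why: Cationic monovalent gold activates the ynone for 5-endo-dig attack of the tertiary hydroxyl (cycloisomerisation), forming the 3(2H)-furanone without touching C10.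

Step 11
Reactants: 20 (2R)-5-{3-[(tert-butyldimethylsilyl)oxy]prop-1-en-2-yl}-2-{2-[(tert-butyldiphenylsilyl)oxy]ethyl}-2-methylfuran-3(2H)-one
Product: 21 (2R)-2-{2-[(tert-butyldiphenylsilyl)oxy]ethyl}-5-(3-hydroxyprop-1-en-2-yl)-2-methylfuran-3(2H)-one
Conditions: PPTS (0.2 equiv), MeOH, rt
Reagents that add atoms: none
Why: Acid-catalysed methanolysis cleaves the primary TBS ether far faster than the TBDPS ether (selective desilylation).

Step 12
Reactants: 21 (2R)-2-{2-[(tert-butyldiphenylsilyl)oxy]ethyl}-5-(3-hydroxyprop-1-en-2-yl)-2-methylfuran-3(2H)-one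
Product: 22 2-[(5R)-5-{2-[(tert-butyldiphenylsilyl)oxy]ethyl}-5-methyl-4-oxo-4,5-dihydrofuran-2-yl]prop-2-en-1-yl acetate
Conditions: Ac2O, pyridine, CH2Cl2, 0 °C
Reagents that add atoms: acetic anhydride, CC(=O)OC(C)=O
Why: Simple acetylation installs the C15 acetate early, so no protecting-group change is needed after the macrocycle is formed.

Step 13
Reactants: 22 2-[(5R)-5-{2-[(tert-butyldiphenylsilyl)oxy]ethyl}-5-methyl-4-oxo-4,5-dihydrofuran-2-yl]prop-2-en-1-yl acetate
Product: 23 2-[(5R)-5-(2-hydroxyethyl)-5-methyl-4-oxo-4,5-dihydrofuran-2-yl]prop-2-en-1-yl acetate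
Conditions: HF·pyridine, pyridine, THF, 0 °C → rt
Reagents that add atoms: none
Why: Buffered fluoride desilylation removes the TBDPS group under near-neutral conditions that spare the acetate and the furanone.

Step 14
Reactants: 23 2-[(5R)-5-(2-hydroxyethyl)-5-methyl-4-oxo-4,5-dihydrofuran-2-yl]prop-2-en-1-yl acetate
Product: 24 2-[(5R)-5-methyl-4-oxo-5-(2-oxoethyl)-4,5-dihydrofuran-2-yl]prop-2-en-1-yl acetate
Conditions: Dess–Martin periodinane, CH2Cl2, 0 °C → rt; used at once
Reagents that add atoms: none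
Why: Dess–Martin oxidation gives the C8 aldehyde without base, which avoids E1cB loss of the β-furanone oxygen.

**Fragment B**

Step 15
Reactants: 25 (2S)-5-oxooxolane-2-carboxylic acid
Product: 26 (5S)-5-(hydroxymethyl)oxolan-2-one
Conditions: BH3·SMe2, THF, 0 °C → rt; MeOH
Reagents that add atoms: none
Why: Borane reduces the carboxylic acid chemoselectively in the presence of the lactone and does not touch the stereocentre.

Step 16
Reactants: 26 (5S)-5-(hydroxymethyl)oxolan-2-one
Product: 27 (2S)-5-oxooxolane-2-carbaldehyde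
Conditions: Dess–Martin periodinane, CH2Cl2, rt; crude
Reagents that add atoms: none
Why: Neutral Dess–Martin oxidation gives the α-oxygenated aldehyde without epimerisation; it is carried on crude.

Step 17
Reactants: 27 (2S)-5-oxooxolane-2-carbaldehyde
Product: 28 (5S)-5-ethenyloxolan-2-one
Conditions: Ph3PCH3Br, KN(SiMe3)2, THF, 0 °C; then 27, −78 → 0 °C
Reagents that add atoms: methyltriphenylphosphonium bromide, C[P+](c1ccccc1)(c1ccccc1)c1ccccc1.[Br-]
Why: Wittig methylenation at low temperature converts the aldehyde into the C6 vinyl group (future C5) faster than the ylide attacks the lactone or epimerises the centre.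

Step 18
Reactants: 28 (5S)-5-ethenyloxolan-2-one
Product: 30 (5S)-5-ethenyl-3-(phenylselanyl)oxolan-2-one (C3 epimers), via lithium enolate 29 (not isolated)
Conditions: LiN(i-Pr)2, THF, −78 °C; PhSeBr, −78 °C
Reagents that add atoms: phenylselanyl bromide, Br[Se]c1ccccc1
Why: α-Selenenylation of the lactone enolate installs the group later used to introduce the ring double bond; the C3 configuration is irrelevant.

Step 19
Reactants: 30 (5S)-5-ethenyl-3-(phenylselanyl)oxolan-2-one
Product: 32 (5S)-5-ethenyl-3-(hydroxymethyl)-3-(phenylselanyl)oxolan-2-one (C3 epimers), via lithium enolate 31 (not isolated)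
Conditions: LiN(i-Pr)2, THF, −78 °C; CH2O (gas, from cracked paraformaldehyde), −78 → −40 °C; sat. aq. NH4Cl
Reagents that add atoms: formaldehyde, C=O
Why: Aldol hydroxymethylation of the selenium-stabilised enolate adds the future C13 carbon.

Step 20
Reactants: 32 (5S)-5-ethenyl-3-(hydroxymethyl)-3-(phenylselanyl)oxolan-2-one
Product: 34 (5R)-5-ethenyl-3-(hydroxymethyl)furan-2(5H)-one, via selenoxide 33 (not isolated)
Conditions: 30 % aq. H2O2, pyridine, CH2Cl2, 0 °C → rt
Reagents that add atoms: none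
Why: Selenoxide syn-elimination goes toward the ring CH2 and away from the carbinol carbon, giving the endocyclic butenolide; the descriptor changes to R only through CIP priorities.

Step 21
Reactants: 34 (5R)-5-ethenyl-3-(hydroxymethyl)furan-2(5H)-one
Product: 35 (5R)-3-(bromomethyl)-5-ethenylfuran-2(5H)-one
Conditions: CBr4, PPh3, CH2Cl2, 0 °C
Reagents that add atoms: carbon tetrabromide, BrC(Br)(Br)Br
Why: Appel bromination converts the allylic alcohol into the bromide under neutral conditions that do not enolise the γ-position.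

**Fragment union and endgame**

Step 22
Reactants: 24 2-[(5R)-5-methyl-4-oxo-5-(2-oxoethyl)-4,5-dihydrofuran-2-yl]prop-2-en-1-yl acetate; 35 (5R)-3-(bromomethyl)-5-ethenylfuran-2(5H)-one
Product: 37 2-[(5R)-5-{(2S)-2-[(2R,3R)-2-ethenyl-4-methylidene-5-oxooxolan-3-yl]-2-hydroxyethyl}-5-methyl-4-oxo-4,5-dihydrofuran-2-yl]prop-2-en-1-yl acetate, via allylzinc bromide 36 (not isolated)
Conditions: Zn dust, THF/sat. aq. NH4Cl (2:1), 0 °C → rt
Reagents that add atoms: none
Why: Barbier allylation: the allylzinc adds through its γ-carbon in a chair Zimmerman–Traxler transition state, anti to the C6 vinyl group (trans lactone, 7R), and its ring-fixed E-type geometry gives the anti C7/C8 relationship (8S) while forming the α-methylene lactone.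

Step 23
Reactants: 37 (the alcohol from step 22); 38 angelic acid [(2Z)-2-methylbut-2-enoic acid]
Product: 40 (1S)-2-[(2R)-5-(3-acetoxyprop-1-en-2-yl)-2-methyl-3-oxo-2,3-dihydrofuran-2-yl]-1-[(2R,3R)-2-ethenyl-4-methylidene-5-oxooxolan-3-yl]ethyl (2Z)-2-methylbut-2-enoate, via mixed anhydride 39 (not isolated)
Conditions: 38, 2,4,6-Cl3C6H2COCl, i-Pr2NEt, toluene, rt, 2 h; then 37, 70 °C
Reagents that add atoms: none
Why: Yamaguchi esterification through the mixed anhydride, run without a nucleophilic catalyst, acylates the hindered C8 hydroxyl without Z-to-E isomerisation of the angelate and blocks translactonisation.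

Step 24
Reactants: 40 (the angelate diene from step 23)
Product: 41 (6R,7R,8S,10R,4Z)-15-acetoxy-8-[(2Z)-2-methylbut-2-enoyloxy]-1-oxo-3,10-epoxygermacra-2,4,11(13)-trien-12,6-olide
Conditions: second-generation Hoveyda–Grubbs catalyst (20 mol %), 1,4-benzoquinone (20 mol %), toluene (1 mM), 80 °C
Reagents that add atoms: none
Why: Ring-closing metathesis starts at the monosubstituted C6 vinyl group and closes onto the 1,1-disubstituted alkene with loss of ethylene, the nine-membered oxa-bridged ring enforcing the 4Z geometry; the electron-poor exocyclic methylene and the angelate alkene do not react.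

**Compound list**
1 | (S)-lactic acid | C[C@H](O)C(=O)O | starting material
2 | pivalaldehyde | CC(C)(C)C=O | starting material
3 | (2S,5S)-2-tert-butyl-5-methyl-1,3-dioxolan-4-one | C[C@@H]1O[C@H](C(C)(C)C)OC1=O | intermediate
4 | lithium (2S)-2-tert-butyl-5-methyl-1,3-dioxol-4-olate | [Li+].[O-]C1=C(C)O[C@H](C(C)(C)C)O1 | intermediate
5 | (2S,5R)-2-tert-butyl-5-methyl-5-(prop-2-en-1-yl)-1,3-dioxolan-4-one | C[C@]1(CC=C)O[C@H](C(C)(C)C)OC1=O | intermediate
6 | 2-[(2S,4R)-2-tert-butyl-4-methyl-5-oxo-1,3-dioxolan-4-yl]acetaldehyde | C[C@]1(CC=O)O[C@H](C(C)(C)C)OC1=O | intermediate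
7 | (2S,5R)-2-tert-butyl-5-(2-hydroxyethyl)-5-methyl-1,3-dioxolan-4-one | C[C@]1(CCO)O[C@H](C(C)(C)C)OC1=O | intermediate
8 | (3R)-3-hydroxy-3-methyloxolan-2-one | C[C@@]1(O)CCOC1=O | intermediate
9 | (2R)-2,4-dihydroxy-N-methoxy-N,2-dimethylbutanamide | CON(C)C(=O)[C@](C)(O)CCO | intermediate
10 | (2R)-4-[(tert-butyldiphenylsilyl)oxy]-2-hydroxy-N-methoxy-N,2-dimethylbutanamide | CON(C)C(=O)[C@](C)(O)CCO[Si](c1ccccc1)(c1ccccc1)C(C)(C)C | intermediate
11 | (2R)-4-[(tert-butyldiphenylsilyl)oxy]-N-methoxy-N,2-dimethyl-2-[(trimethylsilyl)oxy]butanamide | CON(C)C(=O)[C@](C)(O[Si](C)(C)C)CCO[Si](c1ccccc1)(c1ccccc1)C(C)(C)C | intermediate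
12 | 2-bromoprop-2-en-1-ol | OCC(Br)=C | starting material
13 | [(2-bromoprop-2-en-1-yl)oxy](tert-butyl)dimethylsilane | C=C(Br)CO[Si](C)(C)C(C)(C)C | intermediate
14 | ethynyltrimethylsilane | C#C[Si](C)(C)C | starting material
15 | tert-butyldimethyl{[2-methylidene-4-(trimethylsilyl)but-3-yn-1-yl]oxy}silane | C=C(CO[Si](C)(C)C(C)(C)C)C#C[Si](C)(C)C | intermediate
16 | tert-butyldimethyl[(2-methylidenebut-3-yn-1-yl)oxy]silane | C=C(CO[Si](C)(C)C(C)(C)C)C#C | intermediate
17 | lithium 3-{[(tert-butyldimethylsilyl)oxy]methyl}but-3-en-1-yn-1-ide | [Li+].[C-]#CC(=C)CO[Si](C)(C)C(C)(C)C | intermediate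
18 | (3R)-7-{[(tert-butyldimethylsilyl)oxy]methyl}-1-[(tert-butyldiphenylsilyl)oxy]-3-methyl-3-[(trimethylsilyl)oxy]oct-7-en-5-yn-4-one | C=C(CO[Si](C)(C)C(C)(C)C)C#CC(=O)[C@](C)(O[Si](C)(C)C)CCO[Si](c1ccccc1)(c1ccccc1)C(C)(C)C | intermediate
19 | (3R)-7-{[(tert-butyldimethylsilyl)oxy]methyl}-1-[(tert-butyldiphenylsilyl)oxy]-3-hydroxy-3-methyloct-7-en-5-yn-4-one | C=C(CO[Si](C)(C)C(C)(C)C)C#CC(=O)[C@](C)(O)CCO[Si](c1ccccc1)(c1ccccc1)C(C)(C)C | intermediate
20 | (2R)-5-{3-[(tert-butyldimethylsilyl)oxy]prop-1-en-2-yl}-2-{2-[(tert-butyldiphenylsilyl)oxy]ethyl}-2-methylfuran-3(2H)-one | C=C(CO[Si](C)(C)C(C)(C)C)C1=CC(=O)[C@@](C)(CCO[Si](c2ccccc2)(c2ccccc2)C(C)(C)C)O1 | intermediate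
21 | (2R)-2-{2-[(tert-butyldiphenylsilyl)oxy]ethyl}-5-(3-hydroxyprop-1-en-2-yl)-2-methylfuran-3(2H)-one | C=C(CO)C1=CC(=O)[C@@](C)(CCO[Si](c2ccccc2)(c2ccccc2)C(C)(C)C)O1 | intermediate
22 | 2-[(5R)-5-{2-[(tert-butyldiphenylsilyl)oxy]ethyl}-5-methyl-4-oxo-4,5-dihydrofuran-2-yl]prop-2-en-1-yl acetate | C=C(COC(C)=O)C1=CC(=O)[C@@](C)(CCO[Si](c2ccccc2)(c2ccccc2)C(C)(C)C)O1 | intermediate
23 | 2-[(5R)-5-(2-hydroxyethyl)-5-methyl-4-oxo-4,5-dihydrofuran-2-yl]prop-2-en-1-yl acetate | C=C(COC(C)=O)C1=CC(=O)[C@@](C)(CCO)O1 | intermediate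
24 | 2-[(5R)-5-methyl-4-oxo-5-(2-oxoethyl)-4,5-dihydrofuran-2-yl]prop-2-en-1-yl acetate | C=C(COC(C)=O)C1=CC(=O)[C@@](C)(CC=O)O1 | intermediate
25 | (2S)-5-oxooxolane-2-carboxylic acid | OC(=O)[C@@H]1CCC(=O)O1 | starting material
26 | (5S)-5-(hydroxymethyl)oxolan-2-one | OC[C@@H]1CCC(=O)O1 | intermediate
27 | (2S)-5-oxooxolane-2-carbaldehyde | O=C[C@@H]1CCC(=O)O1 | intermediate
28 | (5S)-5-ethenyloxolan-2-one | C=C[C@@H]1CCC(=O)O1 | intermediate
29 | lithium (5S)-5-ethenyl-4,5-dihydrofuran-2-olate | [Li+].[O-]C1=CC[C@@H](C=C)O1 | intermediate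
30 | (5S)-5-ethenyl-3-(phenylselanyl)oxolan-2-one | C=C[C@@H]1CC([Se]c2ccccc2)C(=O)O1 | intermediate
31 | lithium (5S)-5-ethenyl-3-(phenylselanyl)-4,5-dihydrofuran-2-olate | [Li+].[O-]C1=C([Se]c2ccccc2)C[C@@H](C=C)O1 | intermediate
32 | (5S)-5-ethenyl-3-(hydroxymethyl)-3-(phenylselanyl)oxolan-2-one | C=C[C@@H]1CC(CO)([Se]c2ccccc2)C(=O)O1 | intermediate
33 | (5S)-5-ethenyl-3-(hydroxymethyl)-3-(phenylseleninyl)oxolan-2-one | C=C[C@@H]1CC(CO)([Se](=O)c2ccccc2)C(=O)O1 | intermediate
34 | (5R)-5-ethenyl-3-(hydroxymethyl)furan-2(5H)-one | C=C[C@@H]1C=C(CO)C(=O)O1 | intermediate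
35 | (5R)-3-(bromomethyl)-5-ethenylfuran-2(5H)-one | C=C[C@@H]1C=C(CBr)C(=O)O1 | intermediate
36 | bromo{[(5R)-5-ethenyl-2-oxo-2,5-dihydrofuran-3-yl]methyl}zinc | C=C[C@@H]1C=C(C[Zn]Br)C(=O)O1 | intermediate
37 | 2-[(5R)-5-{(2S)-2-[(2R,3R)-2-ethenyl-4-methylidene-5-oxooxolan-3-yl]-2-hydroxyethyl}-5-methyl-4-oxo-4,5-dihydrofuran-2-yl]prop-2-en-1-yl acetate | C=C1C(=O)O[C@H](C=C)[C@H]1[C@@H](O)C[C@@]1(C)OC(C(=C)COC(C)=O)=CC1=O | intermediate
38 | angelic acid, (2Z)-2-methylbut-2-enoic acid | C/C=C(/C)C(=O)O | starting material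
39 | (2Z)-2-methylbut-2-enoic 2,4,6-trichlorobenzoic anhydride | C/C=C(/C)C(=O)OC(=O)c1c(Cl)cc(Cl)cc1Cl | intermediate
40 | (1S)-2-[(2R)-5-(3-acetoxyprop-1-en-2-yl)-2-methyl-3-oxo-2,3-dihydrofuran-2-yl]-1-[(2R,3R)-2-ethenyl-4-methylidene-5-oxooxolan-3-yl]ethyl (2Z)-2-methylbut-2-enoate | C=C1C(=O)O[C@H](C=C)[C@H]1[C@@H](OC(=O)/C(C)=C\C)C[C@@]1(C)OC(C(=C)COC(C)=O)=CC1=O | intermediate
41 | (6R,7R,8S,10R,4Z)-15-acetoxy-8-[(2Z)-2-methylbut-2-enoyloxy]-1-oxo-3,10-epoxygermacra-2,4,11(13)-trien-12,6-olide | C=C1C(=O)O[C@@H]2/C=C(/COC(C)=O)C3=CC(=O)[C@@](C)(C[C@H](OC(=O)/C(C)=C\C)[C@@H]12)O3 | target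

**Totals**
Total steps: 24. Longest linear sequence: 14 steps (steps 1–5, 9–14, 22–24, from (S)-lactic acid).

**Three steps most likely to fail, with fallbacks**

Step 24 (ring-closing metathesis). The ring is strained and the partner alkene is hindered and electron-poor, so dimerisation may win. The fallback inverts the order of ring closure and acylation. It sets out from alcohol 37, which is cyclised without the bulky ester (same catalyst, toluene, 1 mM, 80 °C) to the macrocyclic alcohol (6R,7R,8S,10R,4Z)-15-acetoxy-8-hydroxy-1-oxo-3,10-epoxygermacra-2,4,11(13)-trien-12,6-olide F1. F1 is then esterified with 38 through the mixed anhydride 39 as in step 23, and the route is rejoined at target 41.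

Step 22 (Barbier allylation). The risk is the C8 configuration if a boat or open transition state competes. The fallback corrects the centre by inversion instead of relying on the allylation. It sets out from 24 and 35; the epimeric alcohol 2-[(5R)-5-{(2R)-2-[(2R,3R)-2-ethenyl-4-methylidene-5-oxooxolan-3-yl]-2-hydroxyethyl}-5-methyl-4-oxo-4,5-dihydrofuran-2-yl]prop-2-en-1-yl acetate F2 is separated and esterified with 38 under Mitsunobu conditions (PPh3, DIAD, toluene, 0 °C → rt). This inverts C8 and comes back to the route at 40, bypassing step 23.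

Step 23 (angeloylation). The alcohol is hindered and the angelate can isomerise to the tiglate. The fallback builds the Z-alkene on the substrate instead of transferring it. It sets out from 37, which is acylated with 2-[bis(2,2,2-trifluoroethoxy)phosphoryl]propanoic acid (DCC, DMAP cat., CH2Cl2, 0 °C) to give the phosphonate ester (1S)-2-[(2R)-5-(3-acetoxyprop-1-en-2-yl)-2-methyl-3-oxo-2,3-dihydrofuran-2-yl]-1-[(2R,3R)-2-ethenyl-4-methylidene-5-oxooxolan-3-yl]ethyl 2-[bis(2,2,2-trifluoroethoxy)phosphoryl]propanoate F3. Still–Gennari olefination of F3 with acetaldehyde (KN(SiMe3)2, 18-crown-6, THF, −78 °C) gives the Z-enoate and comes back to the route at 40.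

**Further compounds**
F1 | step 24 | (6R,7R,8S,10R,4Z)-15-acetoxy-8-hydroxy-1-oxo-3,10-epoxygermacra-2,4,11(13)-trien-12,6-olide | C=C1C(=O)O[C@@H]2/C=C(/COC(C)=O)C3=CC(=O)[C@@](C)(C[C@H](O)[C@@H]12)O3
F2 | step 22 | 2-[(5R)-5-{(2R)-2-[(2R,3R)-2-ethenyl-4-methylidene-5-oxooxolan-3-yl]-2-hydroxyethyl}-5-methyl-4-oxo-4,5-dihydrofuran-2-yl]prop-2-en-1-yl acetate | C=C1C(=O)O[C@H](C=C)[C@H]1[C@H](O)C[C@@]1(C)OC(C(=C)COC(C)=O)=CC1=O
F3 | step 23 | (1S)-2-[(2R)-5-(3-acetoxyprop-1-en-2-yl)-2-methyl-3-oxo-2,3-dihydrofuran-2-yl]-1-[(2R,3R)-2-ethenyl-4-methylidene-5-oxooxolan-3-yl]ethyl 2-[bis(2,2,2-trifluoroethoxy)phosphoryl]propanoate | C=C1C(=O)O[C@H](C=C)[C@H]1[C@@H](OC(=O)C(C)P(=O)(OCC(F)(F)F)OCC(F)(F)F)C[C@@]1(C)OC(C(=C)COC(C)=O)=CC1=O
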